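**Assumptions (one line):** atom labels follow atisane numbering (C20 = angular methyl, C17 = exocyclic methylene, C3 = lactone carbonyl). I assume the Diels–Alder gives the required diastereomer, with C14-OTBS trans to C9, as a separable major product.

## Retrosynthetic overview
1. Crotobarin ⇒ α-methylenation of the C15 ketone ⇐ C14-OAc ⇐ C14-OTBS lactone ⇐ hydroxy-ester closed to the δ-lactone (C9–O set by the ring closure).
2. The bicyclo[2.2.2]octane is closed by a Michael addition of PhSO₂CH₂⁻ to a spiro cyclohexenone (C12), followed by intramolecular addition of the sulfonyl carbanion to the C9 ketone. PhSO₂CH₃ supplies C11.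
3. **Key step:** the spiro cyclohexenone comes from a Diels–Alder reaction of a ring-B α-(silyloxymethylene) ketone (C8=C14) with 1-silyloxybutadiene. This forms quaternary C8, installs C14–O and gives C15 as the allylic alcohol.
4. Ring B with C5/C10 comes from (R)-carvone: ozonolysis, Baeyer–Villiger, then tandem cuprate addition/Michael trapping.
5. Ring order: ring B, then ring C (Diels–Alder), then bicyclooctane (Michael/aldol), then lactone.

## Route

**Step 1**
Reactants: 1 (R)-carvone
Product: 2 (5R)-5-acetyl-2-methylcyclohex-2-en-1-one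
Conditions: O₃, CH₂Cl₂/MeOH, −78 °C; then PPh₃
Reagents that add atoms: ozone, [O-][O+]=O (its oxygen ends up in the acetyl group)
Why: Ozonolysis is selective for the electron-rich isopropenyl group over the enone alkene, and the ring stereocentre is untouched.

**Step 2**
Reactants: 2
Product: 3 (5R)-5-acetoxy-2-methylcyclohex-2-en-1-one
Conditions: mCPBA, NaHCO₃, CH₂Cl₂, 0 °C → rt
Reagents that add atoms: mCPBA, O=C(OO)c1cccc(Cl)c1
Why: Baeyer–Villiger oxidation; the secondary ring carbon migrates in preference to methyl, with retention, so the carvone stereocentre becomes a C–OAc centre.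

**Step 3**
Reactants: 3; 4 isopropenylmagnesium bromide; 5 tert-butyl acrylate
Product: 6 tert-butyl 3-[4-acetoxy-1-methyl-6-oxo-2-(prop-1-en-2-yl)cyclohexyl]propanoate
Conditions: 4, CuBr·SMe₂, THF, −78 °C; then 5, HMPA, −78 → −20 °C
Reagents that add atoms: none (the carbon fragments are reactants 4 and 5)
Why: In this tandem conjugate addition/Michael trapping, isopropenyl adds trans to the 5-OAc, setting C5. The enolate then adds to the acrylate anti to the new isopropenyl, giving a quaternary C10 with methyl cis and the chain trans to isopropenyl, as in the target.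

**Step 4**
Reactants: 6
Product: 7 tert-butyl 3-[1-methyl-6-oxo-2-(prop-1-en-2-yl)cyclohex-4-en-1-yl]propanoate (enone C7=C8)
Conditions: DBU, PhH, 80 °C
Reagents that add atoms: none
Why: E1cB loss of AcOH from the β-acetoxy ketone. The carvone-derived centre has already transmitted its stereochemical information, and C5/C10 are unaffected.

**Step 5**
Reactants: 7; 8 ethyl formate
Product: 9 ring-B 2-(hydroxymethylene) ketone (C8=CH–OH, C7 now CH₂)
Conditions: L-Selectride, THF, −78 °C; then 8
Reagents that add atoms: none (the formyl carbon, C14, comes from reactant 8)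
Why: Stork-type 1,4-reduction gives the regiodefined C8 enolate, which undergoes Claisen formylation. C10 is quaternary, so only C8 can enolise.

**Step 6**
Reactants: 9
Product: 10 silyl enol ether dienophile (C8=C14H–OTBS, C9 ketone)
Conditions: TBSCl, imidazole, DMF, rt
Reagents that add atoms: tert-butyldimethylsilyl chloride, CC(C)(C)[Si](C)(C)Cl
Why: O-silylation gives a robust C14–O group that tolerates the sulfonyl carbanion in step 9.

**Step 7**
Reactants: 10; 11 1-(trimethylsilyloxy)buta-1,3-diene
Product: 12 spiro cyclohexenol (C15–OH, C16=C12, C13H₂, C14–OTBS, C9 ketone retained)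
Conditions: Me₂AlCl, CH₂Cl₂, −78 °C → rt; then 1 N HCl, THF
Reagents that add atoms: none (the diene is reactant 11)
Why: Normal-demand Diels–Alder reaction of a 1-oxygenated diene with the Lewis-acid-activated enone. Ortho regiochemistry bonds the OTMS carbon (C15) to C8 and C13 to C14. The diene attacks C8 anti to the axial C10 methyl, which sets C8. The enol-ether geometry and endo alignment set C14 trans to C9.

**Step 8**
Reactants: 12
Product: 13 spiro enone (C15=O conjugated with C16=C12)
Conditions: MnO₂, CH₂Cl₂, rt
Reagents that add atoms: none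
Why: Chemoselective allylic alcohol oxidation; C15 stereochemistry is irrelevant. This creates the β-carbon (C12) needed for the closure.

**Step 9**
Reactants: 13; 14 methyl phenyl sulfone
Product: 15 bicyclo[2.2.2]octane (C11–SO₂Ph, C9–OH, C15 ketone)
Conditions: 14 + LDA (2.5 equiv), THF, −78 → 0 °C; add 13; quench with NH₄Cl
Reagents that add atoms: none (14 is a reactant)
Why: The sulfonyl carbanion adds 1,4 to C12 (Michael). Second deprotonation at C11 and 1,2-addition to the C9 ketone (aldol-type) closes the bicyclooctane. Ring geometry forces C11 onto the face of C14, so the C9 oxygen ends cis to the C10 chain and C12 is fixed. The tert-butyl ester prevents premature lactonisation.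

**Step 10**
Reactants: 15
Product: 16 hydroxy tert-butyl ester (C11H₂)
Conditions: Na(Hg), NaH₂PO₄, MeOH, −20 °C
Reagents that add atoms: none
Why: Reductive desulfonylation. The β-oxygen is a free tertiary alcohol rather than an acyloxy group, which avoids Julia-type elimination; no stereocentre is touched.

**Step 11**
Reactants: 16
Product: 17 δ-lactone (C14-OTBS, C15 ketone, C16H₂)
Conditions: TFA, CH₂Cl₂, 0 °C → rt
Reagents that add atoms: none
Why: tert-Butyl ester cleavage followed by acid-promoted lactonisation of the cis-disposed C9 tertiary alcohol and C3 acid; C9 configuration is retained.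

**Step 12**
Reactants: 17
Product: 18 C14 alcohol
Conditions: HF·pyridine, THF, 0 °C → rt
Reagents that add atoms: none
Why: Desilylation under non-basic conditions, avoiding retro-aldol or oxa-Michael chemistry; C14 configuration is retained.

**Step 13**
Reactants: 18
Product: 19 C14 acetate
Conditions: Ac₂O, DMAP, Et₃N, CH₂Cl₂, rt
Reagents that add atoms: acetic anhydride, CC(=O)OC(C)=O
Why: Acylation of the hindered secondary alcohol with retention. The acetate is not β-eliminable because C8 is quaternary.

**Step 14**
Reactants: 19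
Product: 20 crotobarin
Conditions: (CH₂O)ₙ, iPr₂NH₂⁺ CF₃CO₂⁻, THF, 65 °C
Reagents that add atoms: paraformaldehyde, C=O (supplies C17)
Why: Mannich/elimination α-methylenation (Gras conditions) at the only enolisable α-carbon (C16); the other α-carbon, C8, is quaternary.

## Compound list
1 | (R)-carvone, (5R)-2-methyl-5-(prop-1-en-2-yl)cyclohex-2-en-1-one | CC1=CC[C@H](CC1=O)C(C)=C | starting material
2 | (5R)-5-acetyl-2-methylcyclohex-2-en-1-one | CC1=CC[C@H](CC1=O)C(C)=O | intermediate
3 | (5R)-5-acetoxy-2-methylcyclohex-2-en-1-one | CC1=CC[C@H](CC1=O)OC(C)=O | intermediate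
4 | isopropenylmagnesium bromide | C=C(C)[Mg]Br | starting material
5 | tert-butyl acrylate | C=CC(=O)OC(C)(C)C | starting material
6 | tert-butyl 3-[4-acetoxy-1-methyl-6-oxo-2-(prop-1-en-2-yl)cyclohexyl]propanoate (isopropenyl and methyl cis, chain trans) | O=C1C[C@H](OC(C)=O)C[C@@H](C(C)=C)[C@]1(C)CCC(=O)OC(C)(C)C | intermediate
7 | ring-B enone (C7=C8) | O=C1C=CC[C@@H](C(C)=C)[C@]1(C)CCC(=O)OC(C)(C)C | intermediate
8 | ethyl formate | CCOC=O | starting material
9 | 2-(hydroxymethylene) ketone | O=C1C(=CO)CC[C@@H](C(C)=C)[C@]1(C)CCC(=O)OC(C)(C)C | intermediate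
10 | 2-(TBS-oxymethylene) ketone (dienophile) | O=C1C(=CO[Si](C)(C)C(C)(C)C)CC[C@@H](C(C)=C)[C@]1(C)CCC(=O)OC(C)(C)C | intermediate
11 | 1-(trimethylsilyloxy)buta-1,3-diene | C=CC=CO[Si](C)(C)C | starting material
12 | spiro cyclohexenol (C15 stereocentre unassigned) | OC1C=CC[C@H](O[Si](C)(C)C(C)(C)C)[C@]12CC[C@@H](C(C)=C)[C@](C)(CCC(=O)OC(C)(C)C)C2=O | intermediate
13 | spiro enone | O=C1C=CC[C@H](O[Si](C)(C)C(C)(C)C)[C@]12CC[C@@H](C(C)=C)[C@](C)(CCC(=O)OC(C)(C)C)C2=O | intermediate
14 | methyl phenyl sulfone | CS(=O)(=O)c1ccccc1 | starting material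
15 | bicyclic sulfone alcohol (C11 stereocentre unassigned) | C1C(=O)[C@]23CC[C@@H](C(C)=C)[C@](C)(CCC(=O)OC(C)(C)C)[C@@]2(O)C(S(=O)(=O)c2ccccc2)[C@H]1C[C@@H]3O[Si](C)(C)C(C)(C)C | intermediate
16 | desulfonylated hydroxy-ester | C1C(=O)[C@]23CC[C@@H](C(C)=C)[C@](C)(CCC(=O)OC(C)(C)C)[C@@]2(O)C[C@H]1C[C@@H]3O[Si](C)(C)C(C)(C)C | intermediate
17 | TBS lactone | C1C(=O)[C@]23CC[C@@H](C(=C)C)[C@]4(C)CCC(=O)O[C@@]42C[C@H]1C[C@@H]3O[Si](C)(C)C(C)(C)C | intermediate
18 | C14 alcohol | C1C(=O)[C@]23CC[C@@H](C(=C)C)[C@]4(C)CCC(=O)O[C@@]42C[C@H]1C[C@@H]3O | intermediate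
19 | C14 acetate (16-nor-methylene ketone) | C1C(=O)[C@]23CC[C@@H](C(=C)C)[C@]4(C)CCC(=O)O[C@@]42C[C@H]1C[C@@H]3OC(C)=O | intermediate
20 | crotobarin | C=C1C(=O)[C@]23CC[C@@H](C(=C)C)[C@]4(C)CCC(=O)O[C@@]42C[C@H]1C[C@@H]3OC(C)=O | target

**Total steps:** 14. **Longest linear sequence:** 14.

**Three steps most likely to fail**
1. **Step 7 (Diels–Alder):** the β-silyloxy enone is a poor push–pull dienophile, and the C14 diastereoselectivity depends on enol-ether geometry. Fallback: assemble the spiro ring stepwise instead, by a Lewis-acid Mukaiyama–Michael of a silyloxydiene onto the formyl ketone followed by intramolecular aldol closure, then oxidise and continue.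
2. **Step 9 (Michael/aldol closure):** it needs chemoselective 1,4-addition, and the hindered C9 ketone sits between two quaternary centres. Fallback: add ICH₂Li to the C9 ketone and close by a Giese-type 6-exo radical cyclisation onto the enone (Bu₃SnH, AIBN), in place of the carbanion closure.
3. **Step 3 (quaternary C10 by Michael trapping):** the tetrasubstituted enolate is hindered. Fallback: trap the cuprate enolate as its TMS enol ether (TMSCl) and perform a TiCl₄-mediated Mukaiyama–Michael with tert-butyl acrylate.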